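You can lose a lot of target on paper by counting the half-lives of the capture step over the whole run. That count treats the charge as present from the start, and here none of it is in solution then.

| setting | elm | oak | birch |
|---|---|---|---|
| solid substrate | 0.77 M | 0.77 M | 0.77 M |
| capture agent | 0.0800 M | 0.150 M | 0.300 M |
| time | 25 s | 25 s | 25 s |

    2 starting material → self-condensation product (k1 = 0.071 M⁻¹ s⁻¹)
    intermediate B ⇌ intermediate D (K2 = 0.54, k2 = 0.018 s⁻¹)
    intermediate A ⇌ intermediate B (K3 = 0.40, k3 = 0.057 s⁻¹)
    starting material → intermediate C (k4 = 0.32 s⁻¹)
    starting material → intermediate A (k5 = 0.67 s⁻¹)
    intermediate B → target (k6 = 0.051 s⁻¹)
    intermediate C → intermediate A (k7 = 0.026 s⁻¹)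
    solid substrate ⇌ starting material, rate k8*(cs8 - [starting material]) while solid is left; crystals form when [starting material] > cs8 (cs8 = 0.70 M, k8 = 0.041 s⁻¹)
    capture agent + intermediate A → trapped intermediate (k9 = 0.11 M⁻¹ s⁻¹)

- percentages count the solid substrate that a species holds: one self-condensation product counts as two
- a step written with two of one species runs at k times the square of its concentration and takes two of it each time
- solid, in amounts per volume of the solution: solid substrate
- at the start none of the solid substrate is in solution
- "hardly changes" means that all values lie within two and a half points (for a concentration: within two and a half percent of the largest)
- run time (elm): 25 s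

- amount of target at the end, in percent of the solid substrate charged for elm, oak, birch, in this order
- how that number moves from the first to the last of them (rises all the way / falls, then rises / falls all the way / rises, then falls / hardly changes)

The bench rule goes first. Taken as pseudo-first-order, intermediate A has a capture half-life of 79 s in elm and 21.0 s in birch. Over 25 s, the count takes 19.7% of it in elm and 56.2% in birch.

One ratio shows where this stops working. The solid enters at up to 0.0373 s⁻¹ of the charge, so it needs at least this long:

charge time = 26.8 s; run / charge time = 0.933

The run is shorter than the charge time, so you are feeding throughout. Starting material passes on with a half-life of 0.700 s, far shorter than the run. Intermediate A therefore receives a steady stream, and 67.7% of what these two steps carry goes to it directly.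

Steadily growing intermediate A makes target late, on average at 16.7 s. The intermediate A used then entered, on average, half that time earlier. This gives the exposure window, the mean time a future target molecule stands open to capture:

window = 8.33 s, a third of the run

Target kept is the exponential of minus the capture rate constant, times the capture agent charge, times the window:

elm 0.929; oak 0.872; birch 0.760

For the scale, I hold intermediate B in steady balance with intermediate A. It forms from intermediate A and leaves back, to target and to intermediate D, which gives it 21.2% of their pool. I count the direct stream and start the clock one settling time late, 3.72 s:

target without capture = 6.18% of the charge

My row is 0.0574, 0.0539 and 0.0469. Its spread of 1.05% of the charge is inside the band of 2.5 points, so my shape is: hardly changes.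

The forecast gave 6%, 5.6% and 4.9%, with the shape hardly changes, on this ground: “More capture agent takes a growing share of A”.

The flask gives 5.45%, 5.24% and 4.83%, so the shape is hardly changes, and my elm figure stands above its result. At 25.0 s, birch holds 13.3% as trapped intermediate and 37.1% as intermediate A. For oak against elm, the window of 8.33 s gives a kept ratio of 0.938. The flask holds target at 5.24% in oak and 5.45% in elm, a ratio of 0.961.

The numbers were set for the occasion; the result is computed.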